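**Plan**

Numbering: ring C1 (C=O), C2=C3, C4 (OMe), C5 (CH2), C6 (quaternary); side chain Ca (CHMe)–Cb (CHOH)–aryl; allyl group C7H2–C8H=C9H2 on C6.
Enabling feature: C7 is bonded to C6, the α-carbon of the C1 ketone, so C7 is the β (homoenolate) carbon. A bond drawn from C7 to C1 turns the 6-allyl ketone into a bicyclo[4.1.0]heptan-1-ol (three-membered ring C1–C6–C7) plus a vinyl halide.
Retrosynthetic cuts, in order: C2=C3 (back to the saturated ketone); C7–C8 (vinyl bromide off); C6–C7 together with C1–C7 (methylene off the C1=C6 silyl enol ether); Cb–aryl (aryl metal off an aldehyde); C6–Ca (nitropropene off 4-methoxycyclohexanone).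
Forward order: the six-membered ring is bought; the chain is joined C6–Ca, then Cb–aryl; the cyclopropane is closed across C1=C6 and reopened at C1–C7 as C7–C8 forms; C2=C3 comes last.
Stereochemistry: an (R)-pyrrolidine catalyst sets Ca and, by picking one enantiotopic α-carbon, C4. Cb is relayed from Ca (Felkin–Anh). C6 is relayed from Ca (A(1,3) strain) in the cyclopropanation and is not touched afterwards.

Key step: step 6

Remark: C6 is α to the ketone and configurationally labile in every intermediate before step 5, where it is erased on purpose; these compounds are drawn as step 1 should deliver them and either C6 epimer serves equally. The catalyst of step 1 is assumed to be purchasable in the (R) series.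

Step 1
Reactants: 1 4-methoxycyclohexan-1-one; 2 (E)-1-nitroprop-1-ene
Product: 3 (2R,4R)-4-methoxy-2-[(2R)-1-nitropropan-2-yl]cyclohexan-1-one
Conditions: 1 (3 equiv), 1-[3,5-bis(trifluoromethyl)phenyl]-3-{[(2R)-pyrrolidin-2-yl]methyl}thiourea (20 mol %), butanoic acid (10 mol %), neat, 0 °C
Reagents that add atoms: none
Why: Enamine-catalysed asymmetric Michael addition run as a desymmetrisation: the (R)-pyrrolidine enamine should meet the thiourea-bound (E)-nitroalkene in a synclinal arrangement that gives the syn C6/Ca pair with Ca (R), while axial attack on the half-chair that avoids a syn-axial clash between the C4 methoxy group and the incoming electrophile selects one enantiotopic α-carbon and thereby fixes C4 (2,4-trans).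

Step 2
Reactants: 3 (2R,4R)-4-methoxy-2-[(2R)-1-nitropropan-2-yl]cyclohexan-1-one
Product: 5 (2R)-2-[(1R,5R)-5-methoxy-2-oxocyclohexyl]propanal, via potassium nitronate 4 (not isolated)
Conditions: KOH (1.0 equiv), MeOH, 0 °C; then KMnO4 (0.67 equiv), MgSO4, H2O, 0 °C
Reagents that add atoms: potassium permanganate, [K+].[O-][Mn](=O)(=O)=O
Why: Oxidative Nef reaction: permanganate cleaves the C=N bond of nitronate 4 far faster than it attacks the aldehyde formed, and the cold MgSO4-buffered medium should spare the epimerisable Ca centre and avoids the strong acid that would dehydrate a 1,4-keto aldehyde to a furan, so no stereocentre is made or lost.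

Step 3
Reactants: 5 (2R)-2-[(1R,5R)-5-methoxy-2-oxocyclohexyl]propanal; 6 4-bromo-1,2-dimethoxybenzene
Product: 9 (2R,4R)-2-[(1S,2R)-1-(3,4-dimethoxyphenyl)-1-hydroxypropan-2-yl]-4-methoxycyclohexan-1-one, via arylmagnesium bromide 7 (not isolated), via aryltitanium triisopropoxide 8 (not isolated)
Conditions: 6, Mg, THF, rt; ClTi(OiPr)3, −78 → 0 °C; 5, THF, −78 → −20 °C; aq. NH4Cl
Reagents that add atoms: none
Why: Chemoselective organotitanium carbonyl addition under Felkin–Anh control: the weakly basic aryltitanium triisopropoxide should react with the aldehyde and leave the ring ketone alone (a plain Grignard reagent would not discriminate reliably), attacking anti to the ring residue on Ca and past Ca–H, which gives the syn methyl/hydroxyl relation, Cb (S).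

Step 4
Reactants: 9 (2R,4R)-2-[(1S,2R)-1-(3,4-dimethoxyphenyl)-1-hydroxypropan-2-yl]-4-methoxycyclohexan-1-one
Product: 10 (2R,4R)-2-[(1S,2R)-1-(tert-butyldimethylsilyloxy)-1-(3,4-dimethoxyphenyl)propan-2-yl]-4-methoxycyclohexan-1-one
Conditions: TBSCl, imidazole, DMAP (cat.), DMF, rt
Reagents that add atoms: tert-butyldimethylsilyl chloride, CC(C)(C)[Si](C)(C)Cl
Why: Standard imidazole-promoted silylation of a secondary alcohol: the open hydroxy ketone is drawn out of its equilibrium with the cyclic hemiketal, the silyl chloride leaves the ketone unsilylated, and the bulky ether both protects Cb–OH and later shields one face of the ring, with no stereocentre changed.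

Step 5
Reactants: 10 (2R,4R)-2-[(1S,2R)-1-(tert-butyldimethylsilyloxy)-1-(3,4-dimethoxyphenyl)propan-2-yl]-4-methoxycyclohexan-1-one
Product: 11 (4R)-2-[(1S,2R)-1-(tert-butyldimethylsilyloxy)-1-(3,4-dimethoxyphenyl)propan-2-yl]-4-methoxy-1-(trimethylsilyloxy)cyclohex-1-ene
Conditions: TMSCl, NaI, Et3N, MeCN, rt; pentane extraction
Reagents that add atoms: chlorotrimethylsilane, C[Si](C)(C)Cl
Why: Thermodynamically controlled silyl enol ether formation with iodotrimethylsilane made in situ: reversible O-silylation and deprotonation let the isomers equilibrate toward the more substituted C1=C6 alkene, in which the branched substituent escapes A(1,3) strain by turning Ca–H toward the siloxy group, the excess amine keeps the benzylic silyl ether and the methyl ethers safe, C6 is erased while Ca and C4 are untouched, and any faster-hydrolysing C1=C2 isomer can be returned to 10.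

Step 6
Reactants: 11 (4R)-2-[(1S,2R)-1-(tert-butyldimethylsilyloxy)-1-(3,4-dimethoxyphenyl)propan-2-yl]-4-methoxy-1-(trimethylsilyloxy)cyclohex-1-ene
Product: 12 (1R,4R,6R)-6-[(1S,2R)-1-(tert-butyldimethylsilyloxy)-1-(3,4-dimethoxyphenyl)propan-2-yl]-4-methoxy-1-(trimethylsilyloxy)bicyclo[4.1.0]heptane
Conditions: Et2Zn (4 equiv), CH2I2 (4 equiv), CH2Cl2, 0 °C → rt; pyridine, aq. NaHCO3
Reagents that add atoms: diiodomethane, ICI
Why: The 1:1 reagent EtZnCH2I is an electrophilic zinc carbenoid that hands its methylene group to the electron-rich C1=C6 double bond through a concerted butterfly-type transition state, so that C6–C7 and C1–C7 form in one event. The closest known reaction type is the Furukawa variant of the Simmons–Smith cyclopropanation of trimethylsilyl enol ethers, which is established for tetrasubstituted enol ethers of 2-alkylcyclohexanones. The three-membered ring C1–C6–C7 closes by a suprafacial [2+1] cycloaddition (methylene transfer), not by a stepwise displacement. C6 is controlled by Ca: A(1,3) strain with the siloxy group turns Ca–H into the plane of the enol ether, which puts the aryl(silyloxy)methyl group on one face and only the methyl group on the other, so the carbenoid should enter past the methyl group, and C1 follows from C6 because the addition is necessarily cis. The selectivity needed is facial, and the substrate secures it twice, since the open face is also the one trans to the C4 methoxy group; that methoxy group, the only donor that could steer zinc to the wrong face, is homoallylic, pseudoequatorial and lies under the bulky side chain. Keeping Et2Zn and CH2I2 at 1:1 leaves EtZnI and not ZnI2 as the spent reagent, which should protect the TMS ether and the benzylic silyl ether from Lewis acid.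

Step 7
Reactants: 12 (1R,4R,6R)-6-[(1S,2R)-1-(tert-butyldimethylsilyloxy)-1-(3,4-dimethoxyphenyl)propan-2-yl]-4-methoxy-1-(trimethylsilyloxy)bicyclo[4.1.0]heptane
Product: 13 (1R,4R,6R)-6-[(1S,2R)-1-(tert-butyldimethylsilyloxy)-1-(3,4-dimethoxyphenyl)propan-2-yl]-4-methoxybicyclo[4.1.0]heptan-1-ol
Conditions: K2CO3 (0.2 equiv), MeOH, 0 °C
Reagents that add atoms: none
Why: Base-catalysed methanolysis of a trimethylsilyl ether: the TMS group leaves much faster than the hindered TBS group, and low temperature with a catalytic amount of base should keep the strained cyclopropanol from opening, so all stereocentres are retained.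

Step 8
Reactants: 13 (1R,4R,6R)-6-[(1S,2R)-1-(tert-butyldimethylsilyloxy)-1-(3,4-dimethoxyphenyl)propan-2-yl]-4-methoxybicyclo[4.1.0]heptan-1-ol; 14 vinyl bromide (bromoethene)
Product: 15 (2S,4R)-2-[(1S,2R)-1-(tert-butyldimethylsilyloxy)-1-(3,4-dimethoxyphenyl)propan-2-yl]-4-methoxy-2-(prop-2-en-1-yl)cyclohexan-1-one
Conditions: Pd(OAc)2 (10 mol %), XPhos (20 mol %), Cs2CO3 (2 equiv), 14 (1 M in THF, 5 equiv), toluene, 70 °C, sealed tube
Reagents that add atoms: none
Why: Palladium-catalysed ring-opening (homoenolate) cross-coupling of a cyclopropanol, established for aryl halides and less often used with alkenyl halides: vinyl bromide adds oxidatively to zerovalent palladium, the deprotonated cyclopropanol binds to the metal, β-carbon elimination breaks the less substituted C1–C7 bond and restores the C1 ketone, and the resulting alkylpalladium, whose β-carbon C6 carries no hydrogen, can only eliminate reductively to form C7–C8, C6 keeping its configuration because its bonds to C7, Ca and C5 stay intact.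

Step 9
Reactants: 15 (2S,4R)-2-[(1S,2R)-1-(tert-butyldimethylsilyloxy)-1-(3,4-dimethoxyphenyl)propan-2-yl]-4-methoxy-2-(prop-2-en-1-yl)cyclohexan-1-one
Product: 17 (4R,6S)-6-[(1S,2R)-1-(tert-butyldimethylsilyloxy)-1-(3,4-dimethoxyphenyl)propan-2-yl]-4-methoxy-6-(prop-2-en-1-yl)-1-(trimethylsilyloxy)cyclohex-1-ene, via lithium enolate 16 (not isolated)
Conditions: LiN(iPr)2, THF, −78 °C; TMSCl, −78 → 0 °C
Reagents that add atoms: chlorotrimethylsilane, C[Si](C)(C)Cl
Why: Kinetic enolisation and O-silylation: C2 carries the only α-hydrogens of 15, so a single enol ether can form, and the amide base leaves the silyl ether, the methyl ethers and the allyl group untouched.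

Step 10
Reactants: 17 (4R,6S)-6-[(1S,2R)-1-(tert-butyldimethylsilyloxy)-1-(3,4-dimethoxyphenyl)propan-2-yl]-4-methoxy-6-(prop-2-en-1-yl)-1-(trimethylsilyloxy)cyclohex-1-ene
Product: 18 (4S,6S)-6-[(1S,2R)-1-(tert-butyldimethylsilyloxy)-1-(3,4-dimethoxyphenyl)propan-2-yl]-4-methoxy-6-(prop-2-en-1-yl)cyclohex-2-en-1-one
Conditions: Pd(OAc)2 (1.1 equiv), MeCN, rt
Reagents that add atoms: none
Why: Saegusa–Ito oxidation: divalent palladium takes the place of silicon at the enolate, β-hydride elimination of a C3 hydrogen gives the C2=C3 enone, the unactivated allyl double bond is normally tolerated at room temperature, and C4 and C6 are not involved.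

Step 11
Reactants: 18 (4S,6S)-6-[(1S,2R)-1-(tert-butyldimethylsilyloxy)-1-(3,4-dimethoxyphenyl)propan-2-yl]-4-methoxy-6-(prop-2-en-1-yl)cyclohex-2-en-1-one
Product: 19 (4S,6S)-6-[(1S,2R)-1-(3,4-dimethoxyphenyl)-1-hydroxypropan-2-yl]-4-methoxy-6-(prop-2-en-1-yl)cyclohex-2-en-1-one (CNP0138111.1)
Conditions: Bu4NF, AcOH (1:1), THF, 0 °C → rt
Reagents that add atoms: none
Why: Fluoride-induced cleavage of the silyl ether: buffering with acetic acid keeps the medium near neutral, which should prevent γ-deprotonation at C4, loss of methanol and ionisation of the electron-rich benzylic position, so the four stereocentres arrive unchanged in the target.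

**Compound list**

1 | 4-methoxycyclohexan-1-one | COC1CCC(=O)CC1 | starting material
2 | (E)-1-nitroprop-1-ene | C/C=C/[N+](=O)[O-] | starting material
3 | (2R,4R)-4-methoxy-2-[(2R)-1-nitropropan-2-yl]cyclohexan-1-one | C[C@@H](C[N+](=O)[O-])[C@H]1C[C@H](OC)CCC1=O | intermediate
4 | potassium nitronate of 3 | C[C@@H](C=[N+]([O-])[O-])[C@H]1C[C@H](OC)CCC1=O.[K+] | intermediate
5 | (2R)-2-[(1R,5R)-5-methoxy-2-oxocyclohexyl]propanal | C[C@@H](C=O)[C@H]1C[C@H](OC)CCC1=O | intermediate
6 | 4-bromo-1,2-dimethoxybenzene | COc1ccc(Br)cc1OC | starting material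
7 | (3,4-dimethoxyphenyl)magnesium bromide | COc1ccc([Mg]Br)cc1OC | intermediate
8 | (3,4-dimethoxyphenyl)titanium triisopropoxide | COc1ccc([Ti](OC(C)C)(OC(C)C)OC(C)C)cc1OC | intermediate
9 | (2R,4R)-2-[(1S,2R)-1-(3,4-dimethoxyphenyl)-1-hydroxypropan-2-yl]-4-methoxycyclohexan-1-one | C[C@@H]([C@H](O)c1ccc(OC)c(OC)c1)[C@H]2C[C@H](OC)CCC2=O | intermediate
10 | TBS ether of 9, (2R,4R)-2-[(1S,2R)-1-(tert-butyldimethylsilyloxy)-1-(3,4-dimethoxyphenyl)propan-2-yl]-4-methoxycyclohexan-1-one | C[C@@H]([C@H](O[Si](C)(C)C(C)(C)C)c1ccc(OC)c(OC)c1)[C@H]2C[C@H](OC)CCC2=O | intermediate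
11 | tetrasubstituted TMS enol ether, (4R)-2-[(1S,2R)-1-(tert-butyldimethylsilyloxy)-1-(3,4-dimethoxyphenyl)propan-2-yl]-4-methoxy-1-(trimethylsilyloxy)cyclohex-1-ene | C[Si](C)(C)OC1=C([C@@H](C)[C@H](O[Si](C)(C)C(C)(C)C)c2ccc(OC)c(OC)c2)C[C@H](OC)CC1 | intermediate
12 | (1R,4R,6R)-6-[(1S,2R)-1-(tert-butyldimethylsilyloxy)-1-(3,4-dimethoxyphenyl)propan-2-yl]-4-methoxy-1-(trimethylsilyloxy)bicyclo[4.1.0]heptane | C3[C@@]1([C@@H](C)[C@H](O[Si](C)(C)C(C)(C)C)c2ccc(OC)c(OC)c2)C[C@H](OC)CC[C@]13O[Si](C)(C)C | intermediate
13 | (1R,4R,6R)-6-[(1S,2R)-1-(tert-butyldimethylsilyloxy)-1-(3,4-dimethoxyphenyl)propan-2-yl]-4-methoxybicyclo[4.1.0]heptan-1-ol | C3[C@@]1([C@@H](C)[C@H](O[Si](C)(C)C(C)(C)C)c2ccc(OC)c(OC)c2)C[C@H](OC)CC[C@]13O | intermediate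
14 | vinyl bromide (bromoethene) | C=CBr | starting material
15 | (2S,4R)-2-[(1S,2R)-1-(tert-butyldimethylsilyloxy)-1-(3,4-dimethoxyphenyl)propan-2-yl]-4-methoxy-2-(prop-2-en-1-yl)cyclohexan-1-one | C=CC[C@@]1([C@@H](C)[C@H](O[Si](C)(C)C(C)(C)C)c2ccc(OC)c(OC)c2)C[C@H](OC)CCC1=O | intermediate
16 | lithium C1=C2 enolate of 15 | C=CC[C@@]1([C@@H](C)[C@H](O[Si](C)(C)C(C)(C)C)c2ccc(OC)c(OC)c2)C[C@H](OC)CC=C1O[Li] | intermediate
17 | (4R,6S)-6-[(1S,2R)-1-(tert-butyldimethylsilyloxy)-1-(3,4-dimethoxyphenyl)propan-2-yl]-4-methoxy-6-(prop-2-en-1-yl)-1-(trimethylsilyloxy)cyclohex-1-ene | C=CC[C@@]1([C@@H](C)[C@H](O[Si](C)(C)C(C)(C)C)c2ccc(OC)c(OC)c2)C[C@H](OC)CC=C1O[Si](C)(C)C | intermediate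
18 | (4S,6S)-6-[(1S,2R)-1-(tert-butyldimethylsilyloxy)-1-(3,4-dimethoxyphenyl)propan-2-yl]-4-methoxy-6-(prop-2-en-1-yl)cyclohex-2-en-1-one | C=CC[C@@]1([C@@H](C)[C@H](O[Si](C)(C)C(C)(C)C)c2ccc(OC)c(OC)c2)C[C@H](OC)C=CC1=O | intermediate
19 | (4S,6S)-6-[(1S,2R)-1-(3,4-dimethoxyphenyl)-1-hydroxypropan-2-yl]-4-methoxy-6-(prop-2-en-1-yl)cyclohex-2-en-1-one | C=CC[C@@]1([C@@H](C)[C@H](O)c2ccc(OC)c(OC)c2)C[C@H](OC)C=CC1=O | target

Total step count: 11.
Longest linear sequence: 11 steps (1 → 19). Compounds 2, 6 and 14 enter as purchased materials in steps 1, 3 and 8.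

**Steps most likely to fail**

Step 8. The ring-opened organopalladium species may be protonated, or the cyclopropanol may be opened by the base, before coupling occurs. Reductive elimination at the crowded neopentyl carbon may be slow, and vinyl bromide may be consumed by self-coupling. The fallback sets out from 11 and comes back at 15, and makes the C6–C7 bond by enolate alkylation instead. MeLi in THF at 0 °C cleaves the O–Si bond of 11 to give the regiodefined lithium enolate F1. This is alkylated with allyl bromide (THF, DMPU, −78 → 0 °C) on the face left open by the same A(1,3)-controlled conformation of the side chain. Regiospecific generation of an enolate from a silyl enol ether, followed by C-allylation, is long-established chemistry.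

Step 6. Facial selectivity may be poor if the side chain leaves the A(1,3)-controlled conformation or if coordination to the methoxy group steers the zinc reagent. Methylene transfer to the crowded tetrasubstituted double bond may be slow, and the trimethylsilyl group may be lost to Lewis acid during a long reaction. The fallback sets out from 11 and comes back at 15, and puts reagent control in place of substrate control through an enantioselective Tsuji allylation of the silyl enol ether. The conditions are diallyl carbonate, Pd2(dba)3, (R)-4-tert-butyl-2-[2-(diphenylphosphino)phenyl]-4,5-dihydrooxazole and Bu4N[Ph3SiF2] in THF at 25 °C. By analogy with simple 2-alkylcyclohexanone enolates, the (R) ligand should deliver allyl to the required face of C6. No new compound arises on this path (F0).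

Step 1. Enantio- and diastereocontrol may erode with the small aliphatic nitroalkene, the two enantiotopic α-carbons may be discriminated incompletely, and the nitroalkene may oligomerise. The fallback sets out from 1 and comes back at 5, replacing steps 1 and 2, and sets C4 and Ca in two independent reagent-controlled events.
- Compound 1 is deprotonated with the appropriate enantiomer of lithium bis(1-phenylethyl)amide in the presence of TMSCl (THF, −100 °C). This should give (4R)-4-methoxy-1-(trimethylsilyloxy)cyclohex-1-ene F2.
- A branched-selective iridium-catalysed allylic alkylation follows, with (E)-but-2-en-1-yl methyl carbonate, [Ir(cod)Cl]2, a BINOL-derived bis(1-phenylethyl)amine phosphoramidite, CsF and ZnF2. It should give (4R)-2-[(2S)-but-3-en-2-yl]-4-methoxycyclohexan-1-one F3, both C2 epimers of which are usable.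
- Ozonolysis (O3, CH2Cl2, −78 °C; Me2S) turns the vinyl group into the aldehyde of 5.

**Further compounds**

F1 | step 8 | lithium C1=C6 enolate derived from 11 | [Li]OC1=C([C@@H](C)[C@H](O[Si](C)(C)C(C)(C)C)c2ccc(OC)c(OC)c2)C[C@H](OC)CC1
F0 | step 6 | none | none
F2 | step 1 | (4R)-4-methoxy-1-(trimethylsilyloxy)cyclohex-1-ene | C[Si](C)(C)OC1=CC[C@H](OC)CC1
F3 | step 1 | (4R)-2-[(2S)-but-3-en-2-yl]-4-methoxycyclohexan-1-one | C[C@@H](C=C)C1C[C@H](OC)CCC1=O
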